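The readings were computed on assumed constants, noise included.

| flask | starting material | coupling partner | remark | time |
|---|---|---|---|---|
| Monday's | 20 mM | 5 mM | run made earlier |  |
| Wednesday's | 20 mM | 20 mM | run made earlier |  |
| Friday's | 30 mM | 10 mM | run made earlier |  |
| flask | 20 mM | 10.0 mM |  | 3.0 d |

| run | time / h | starting material / % | target / % | isomer of the product / % |
|---|---|---|---|---|
| Monday's | 3.00 | 94.1 | 5.5 | 0 |
| Monday's | 6.00 | 80.9 | 14.4 | 5.1 |
| Monday's | 12.0 | 74.8 | 17.0 | 7.7 |
| Monday's | 25.0 | 73.7 | 18.2 | 6.0 |
| Monday's | 40.0 | 76.3 | 17.7 | 7.7 |
| Wednesday's | 8.00 | 4.3 | 70.4 | 25.9 |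
| Wednesday's | 15.0 | 2.7 | 68.8 | 28.2 |
| Wednesday's | 25.0 | 2.9 | 68.8 | 25.7 |
| Wednesday's | 30.0 | 1.8 | 69.2 | 30.7 |
| Wednesday's | 40.0 | 0.7 | 69.7 | 30.5 |
| Friday's | 3.00 | 68.9 | 27.3 | 4.2 |
| Friday's | 6.00 | 65.6 | 23.9 | 8.5 |
| Friday's | 12.0 | 64.8 | 23.0 | 11.2 |
| Friday's | 25.0 | 68.2 | 23.0 | 11.7 |
| Friday's | 40.0 | 66.2 | 23.2 | 9.4 |

(scatter of a reading: 1 percentage point)

- steps thought possible: starting material + coupling partner + target -> 2 target; starting material + coupling partner -> target; target <-> isomer of the product
- the reaction counts as stopped when no species that holds the starting material changes by six tenths of a point or more over the second half of the time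

- at 3.0 d, what has stopped the reaction, if anything has (the coupling partner has run out first / all of the starting material has reacted / forward and back rates have come level / it is still moving)
- part of the starting material gone at 3.0 d
- the target standing at 3.0 d, as a percentage of the starting material charged
- the isomer of the product standing at 3.0 d, as a percentage of the starting material charged

Begin with a division: take the charged [coupling partner] over the charged [starting material]. In the flask this gives 50.0%, the ceiling, the conversion that a one-for-one limiting reagent allows when starting material is in excess.

Test it at the late end of each run. Monday's division gives 25.0%, and the last reading shows 23.7% gone. Wednesday's gives 100%, with 99.3% gone. Friday's gives 33.3%, with 33.8% gone.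

But test the early end too. Monday's run loses 5.9 percentage points of starting material by 3.00 h, then 13 points by 6.00 h, more in the second equal stretch than in the first. So Monday's start reads slow. Still, Monday's readings stand level from 12.0 h, far short of 3.0 d. Join the two ends: commit to the ceiling for the flask.

The forecast gives 50% gone, target 35.3%, isomer of the product 14.7%, and says the coupling partner has run out first. Its ground: “None of these stops looks like a reversible coupling limit”.

The flask gives 50.0% gone, target 34.9% and isomer of the product 15.1%: the coupling partner has run out first.

    starting material + coupling partner + target → 2 target (k = 169 /M²/min)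
    starting material + coupling partner → target (k = 0.0132 /M/min)
    target ⇌ isomer of the product (K = 0.431, k = 0.00207 /min)

The ceiling of 50.0% stands level with the conversion of 50.0%, and at 3.00 d the flask holds 0% of its coupling partner against 50% of its starting material. Now cut the coupling partner to 4.0 mM in a neighbouring flask, the rest unchanged. Scale the ceiling with that charge: 20.0%. That neighbour gives 20.0% gone, with target at 14.0%, isomer of the product at 6.02% and starting material at 80.0%.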